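The pitfall in an order taken at fixed conversion is that you vary the charge while the rate feels what is left, and what is left, the charge minus a fixed amount used, changes by a larger percentage than the charge.

the same everywhere: left-handed substrate 0.010 M; right-handed substrate 0.010 M; catalyst 6.2 µM; added ligand 11 µM

| flask | partner | remark |
|---|---|---|
| south | 0.011 M | the very flask that is asked about, followed so far |
| flask | 0.0110 M |  |

- south (time / min: left-handed product / %, left-handed substrate / %): 0.200: 30.4, 19.2; 0.667: 35.7, 13.6; 1.00: 36.8, 12.9; 1.50: 36.3, 13.3; 2.50: 36.9, 12.9; 3.00: 37.2, 13.3

(readings scatter by 0.3 percentage points)

* apparent order in partner when 20% of the left-handed substrate and right-handed substrate together are converted (percent change of the rate of making left-handed product for one percent more partner charged)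
* apparent order in catalyst when 20% of the left-handed substrate and right-handed substrate together are converted (percent change of the rate of making left-handed product for one percent more catalyst charged)

- catalyst is single-handed; left-handed substrate and right-handed substrate are mirror images of each other, charged as a racemate, each of them at the stated concentration
- no earlier run changes the charge of catalyst; that part of a forecast is a guess
- no earlier run changes the charge of partner; that part of a forecast is a guess

In this flask the racemate brings 0.0200 M of substrate against 0.0110 M of partner, so partner, with less on hand, is the likely limiting reagent. Suppose each turnover takes one partner. At the mark of 20% the flask has used 0.00400 M, which leaves 0.00700 M. Call the partner leverage the charge divided by what is left at the mark: 1.57. If the rate is first order in partner and more partner leaves the substrates and the working catalyst at the mark unchanged, this leverage is the order.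

But the south readings stall near 36.8% of left-handed product, and a dying catalyst could stall them too. That doesn't touch the subtraction: the first south reading, at 0.200 min, already shows 30.4% of left-handed product, more than the mark, so the mark comes before that reading and before the stall.

The same fact is the real objection, since the earliest south reading already lies past the mark. More partner reaches it sooner, and if catalyst is being lost on the way, it arrives with more catalyst, so this correction points upward. I commit to slightly above 1.57. No run varies the catalyst, so my order there is a guess of 1.

The forecast says 1.4 in partner and 1 in catalyst. It comes down from about 1.6, “Allowing for some saturation or the deactivation alternative”, so on partner it stands below my figure.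

The flask gives 1.7 in partner and 0.86 in catalyst.

    partner + catalyst + right-handed substrate → catalyst + right-handed product (k = 1.70 × 10⁶ /M²/s)
    2 catalyst ⇌ resting dimer (K = 91000 /M, k = 46000 /M/s)
    catalyst + added ligand ⇌ idle complex (K = 35000 /M, k = 38000 /M/s)
    partner + catalyst + left-handed substrate → catalyst + left-handed product (k = 5.00 × 10⁶ /M²/s)

At 1.00 min this flask holds 51.8% of its catalyst free, 17.9% as idle complex and 30.3% as resting dimer. The order in partner stands above the leverage 1.57. Now take a second flask with twice the partner: what is left at the mark rises from 0.00700 M to 0.0180 M, so the leverage reckoning gives a factor of 2.57 on the rate. That flask gives more than this, a factor of 3.09.

The numbers in the tables were generated by integration on assumed constants; noise was put on by code.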